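**Strategy.** Everything rests on forming ring C, the inner phloroglucinol between rings B and D, from acyclic partners. Ring C carries oxygen on C2, C4 and C6 and carbon on C1 (butyryl), C3 (CH2 to ring D) and C5 (CH2 to ring B); this alternating pattern is cut at C1–C2 and C5–C6. A single Diels–Alder/aromatisation joins a 1-methoxy-1,3-bis(trimethylsilyloxy)butadiene, bearing the benzyl-protected ring D arylmethyl on C2 and the ring B arylmethyl on C4, with 1-ethoxyhex-1-yn-3-one, so ring C closes with its butyryl group and both bridges in place. Butyrylation of rings B and D, ether cleavage and union with ring A follow.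

Key step: step 10

Remark: the target has no stereocentre and is treated as the tautomer written; rings B and D are numbered from the carbon bonded to the bridge towards ring C; ethoxyacetylene (hexane solution), N-methoxy-N-methylbutanamide and 1-(2,4,6-trihydroxyphenyl)butan-1-one are taken as catalogue compounds.

**Route**

Step 1
Reactants: 1 2,4,6-trihydroxybenzaldehyde
Product: 2 2,4,6-tris(benzyloxy)benzaldehyde
Conditions: BnBr, K2CO3, DMF, 60 °C
Reagents that add atoms: benzyl bromide, BrCc1ccccc1
Why: Williamson ether synthesis; the formyl group lowers the carbon nucleophilicity of the ring, so O-benzylation of all three phenoxides (the two hydrogen-bonded ortho ones on warming) should prevail over C-benzylation.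

Step 2
Reactants: 3 2,4,6-trihydroxytoluene
Product: 5 2,4,6-trihydroxy-3-methylbenzaldehyde, via aryl iminium chloride 4 (not isolated)
Conditions: POCl3, DMF, EtOAc, 0 °C to rt; then H2O, 50 °C
Reagents that add atoms: N,N-dimethylformamide, CN(C)C=O; water, O
Why: Vilsmeier–Haack formylation; the two free ring carbons are equivalent and the iminium group of 4 deactivates the ring against a second formylation.

Step 3
Reactants: 5 2,4,6-trihydroxy-3-methylbenzaldehyde
Product: 6 2,4,6-tris(benzyloxy)-3-methylbenzaldehyde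
Conditions: BnBr, K2CO3, DMF, 60 °C
Reagents that add atoms: benzyl bromide, BrCc1ccccc1
Why: Williamson ether synthesis, as in step 1, with the aldehyde again tempering C-alkylation at the one remaining ring carbon.

Step 4
Reactants: 7 methyl acetoacetate; 2 2,4,6-tris(benzyloxy)benzaldehyde
Product: 10 methyl (4E)-3-oxo-5-[2,4,6-tris(benzyloxy)phenyl]pent-4-enoate, via acetoacetate dianion 8 (not isolated), via aldol adduct 9 (not isolated)
Conditions: NaH then n-BuLi, THF, 0 °C; 2, –78 to –20 °C; aq. NH4Cl; crude, p-TsOH·H2O (cat.), CH2Cl2, rt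
Reagents that add atoms: none
Why: Weiler dianion aldol addition at the γ-carbon followed by acid-catalysed E1 dehydration through the trialkoxybenzylic cation should give the conjugated E-enone; the racemic carbinol centre of 9 is removed.

Step 5
Reactants: 10 methyl (4E)-3-oxo-5-[2,4,6-tris(benzyloxy)phenyl]pent-4-enoate; 6 2,4,6-tris(benzyloxy)-3-methylbenzaldehyde
Product: 11 methyl (4E)-2-{[2,4,6-tris(benzyloxy)-3-methylphenyl]methylidene}-3-oxo-5-[2,4,6-tris(benzyloxy)phenyl]pent-4-enoate (E/Z mixture at the new alkene)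
Conditions: piperidine (cat.), AcOH (cat.), PhMe, 4 Å MS, 70 °C
Reagents that add atoms: none
Why: Knoevenagel condensation at C2, the only doubly activated methylene; iminium catalysis compensates for the hindered, electron-rich aldehyde, sieves drive the dehydration, and the alkene geometry is irrelevant because the bond is reduced next.

Step 6
Reactants: 11 methyl (4E)-2-{[2,4,6-tris(benzyloxy)-3-methylphenyl]methylidene}-3-oxo-5-[2,4,6-tris(benzyloxy)phenyl]pent-4-enoate
Product: 12 methyl 2-{[2,4,6-tris(benzyloxy)-3-methylphenyl]methyl}-3-oxo-5-[2,4,6-tris(benzyloxy)phenyl]pentanoate (racemic)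
Conditions: H2 (1 atm), Pd/C, Ph2S (cat.), EtOAc, rt
Reagents that add atoms: none
Why: Catalytic hydrogenation over sulfide-poisoned palladium should saturate both the enone and the alkylidene acetoacetate C=C bonds while the poison suppresses hydrogenolysis of the aryl benzyl ethers; C2 forms as a racemate and is flattened again in step 7.

Step 7
Reactants: 12 methyl 2-{[2,4,6-tris(benzyloxy)-3-methylphenyl]methyl}-3-oxo-5-[2,4,6-tris(benzyloxy)phenyl]pentanoate
Product: 13 methyl 2-{[2,4,6-tris(benzyloxy)-3-methylphenyl]methyl}-5-[2,4,6-tris(benzyloxy)phenyl]-3-(trimethylsilyloxy)pent-2-enoate (E/Z mixture)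
Conditions: Me3SiCl, Et3N, PhMe, rt
Reagents that add atoms: chlorotrimethylsilane, C[Si](C)(C)Cl
Why: Silyl enol ether formation by soft enolisation at the more acidic C2–H gives the conjugated 3-silyloxy enoate, the standard first stage of a Chan-type diene synthesis.

Step 8
Reactants: 13 methyl 2-{[2,4,6-tris(benzyloxy)-3-methylphenyl]methyl}-5-[2,4,6-tris(benzyloxy)phenyl]-3-(trimethylsilyloxy)pent-2-enoate
Product: 15 1-methoxy-2-{[2,4,6-tris(benzyloxy)-3-methylphenyl]methyl}-4-{[2,4,6-tris(benzyloxy)phenyl]methyl}-1,3-bis(trimethylsilyloxy)buta-1,3-diene (mixture of double-bond isomers), via lithium dienolate 14 (not isolated)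
Conditions: LiN(i-Pr)2, THF, –78 °C; then Me3SiCl, –78 °C to rt; used crude
Reagents that add atoms: chlorotrimethylsilane, C[Si](C)(C)Cl
Why: Kinetic γ-deprotonation of the vinylogous ester and O-silylation of the dienolate is the established second stage for 2- and 4-substituted 1,3-bis(silyloxy)dienes; the labile diene is filtered from LiCl under argon and not chromatographed.

Step 9
Reactants: 16 ethoxyacetylene; 17 N-methoxy-N-methylbutanamide
Product: 20 1-ethoxyhex-1-yn-3-one, via lithium ethoxyacetylide 18 (not isolated), via tetrahedral adduct 19 (not isolated)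
Conditions: n-BuLi, THF, –78 °C; then 17, –78 to 0 °C; cold aq. NH4Cl
Reagents that add atoms: none
Why: Weinreb ketone synthesis with a lithium acetylide stops at the ketone because chelated adduct 19 persists until the cold, near-neutral quench, which also spares the acid-sensitive ynol ether.

Step 10
Reactants: 15 1-methoxy-2-{[2,4,6-tris(benzyloxy)-3-methylphenyl]methyl}-4-{[2,4,6-tris(benzyloxy)phenyl]methyl}-1,3-bis(trimethylsilyloxy)buta-1,3-diene; 20 1-ethoxyhex-1-yn-3-one
Product: 23 1-[6-ethoxy-2,4-dihydroxy-3-{[2,4,6-tris(benzyloxy)-3-methylphenyl]methyl}-5-{[2,4,6-tris(benzyloxy)phenyl]methyl}phenyl]butan-1-one, via cycloadduct 21 (not isolated), via aryl silyl ether 22 (not isolated)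
Conditions: PhMe (concentrated), 20 to 80 °C, sealed tube; then 1 M HCl, THF, 0 °C
Reagents that add atoms: none
Why: This is the thermal Diels–Alder reaction of a 1-alkoxy-1,3-bis(silyloxy)butadiene with an acetylenic ketone followed by aromatisation, a known route to acylresorcinols, applied here to a 2,4-disubstituted diene. The diene terminus C4 (largest HOMO coefficient) bonds to the ethoxy-bearing alkyne carbon (β to the carbonyl, largest LUMO coefficient) and the ketene-acetal carbon C1 bonds to the acyl-bearing carbon, which creates C5–C6 and C1–C2 of ring C. Ring C closes as a formal [4+2] cycloaddition; if the process is stepwise (Mukaiyama–Michael addition, then attack of the allenolate carbon on the silyloxy-stabilised allyl cation), the second bond forms in a 6-endo closure. Cycloadduct 21 loses methoxytrimethylsilane by 1,4-elimination (methoxy from C1, hydrogen from C4) to give arene 22, and dilute acid removes the remaining silyl group. No stereocentre is created in the product, since both sp3 centres of 21 vanish on aromatisation. The only selectivity needed is regiochemical and is secured by the matched polarisation of the two partners, while the C2 substituent prevents the competing Michael–aldol closure onto the ketone from reaching an arene and the acid-free, moderate heating spares the ynol ether.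

Step 11
Reactants: 23 1-[6-ethoxy-2,4-dihydroxy-3-{[2,4,6-tris(benzyloxy)-3-methylphenyl]methyl}-5-{[2,4,6-tris(benzyloxy)phenyl]methyl}phenyl]butan-1-one
Product: 24 1-[2,4,6-tris(benzyloxy)-3-({3-butanoyl-5-[(3-butanoyl-2,4,6-tris(benzyloxy)phenyl)methyl]-4-ethoxy-2,6-dihydroxyphenyl}methyl)-5-methylphenyl]butan-1-one (butanoyl on C5 of ring D and on C5 of ring B)
Conditions: PrCO2H, (CF3CO)2O, CH2Cl2, 0 °C to rt; then K2CO3, MeOH, rt
Reagents that add atoms: butanoic acid, CCCC(=O)O
Why: Friedel–Crafts acylation by the mixed butanoic trifluoroacetic anhydride can only strike the two tris(benzyloxy)arenes (ring C has no free carbon), each ketone deactivates its ring so ring B should take one acyl group at either of its two equivalent carbons, no metal Lewis acid endangers the benzyl ethers, and the basic methanol treatment cleaves any ester formed on the ring C phenols.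

Step 12
Reactants: 24 bis-butanoylated benzyl ether
Product: 25 1-[3-({3-butanoyl-5-[(3-butanoyl-2,4,6-trihydroxyphenyl)methyl]-4-ethoxy-2,6-dihydroxyphenyl}methyl)-2,4,6-trihydroxy-5-methylphenyl]butan-1-one
Conditions: H2 (1 atm), Pd/C, EtOAc–MeOH, rt
Reagents that add atoms: none
Why: Hydrogenolysis of the nine aryl benzyl ethers under neutral conditions; the ortho-hydroxy aryl ketones that emerge are chelated vinylogous acids that resist reduction, and the ethyl ether is untouched.

Step 13
Reactants: 25 ring C ethyl ether of the tris(butanoylphloroglucinol)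
Product: 26 1-[3-({3-butanoyl-5-[(3-butanoyl-2,4,6-trihydroxyphenyl)methyl]-2,4,6-trihydroxyphenyl}methyl)-2,4,6-trihydroxy-5-methylphenyl]butan-1-one
Conditions: BBr3 (excess), CH2Cl2, –78 to 0 °C; then MeOH, H2O
Reagents that add atoms: none
Why: Lewis-acid ether cleavage in which BBr3 coordinates the C6 ethoxy oxygen of ring C and bromide removes the ethyl group as bromoethane; every ring now carries an acyl group, which disfavours ipso protonation and so protects the methylene bridges.

Step 14
Reactants: 27 1-(2,4,6-trihydroxyphenyl)butan-1-one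
Product: 28 2-butanoyl-3,5-dihydroxy-4,4-dimethylcyclohexa-2,5-dien-1-one (butyrylfilicinic acid)
Conditions: MeI, NaOMe, MeOH, 0 °C to rt
Reagents that add atoms: iodomethane, CI
Why: Base-mediated C-methylation of an acylphloroglucinol, in which the carbon methylated first remains the most nucleophilic site so the second methyl enters the same carbon and dearomatises the ring to the acylfilicinic acid; no stereocentre arises.

Step 15
Reactants: 28 2-butanoyl-3,5-dihydroxy-4,4-dimethylcyclohexa-2,5-dien-1-one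
Product: 29 2-butanoyl-6-[(dimethylamino)methyl]-3,5-dihydroxy-4,4-dimethylcyclohexa-2,5-dien-1-one hydroiodide
Conditions: CH2=NMe2+ I–, MeCN, 0 °C to rt
Reagents that add atoms: N,N-dimethylmethyleneiminium iodide, C[N+](C)=C.[I-]
Why: Mannich reaction of the enolised β-triketone at its only free ring carbon (C6) with a preformed iminium salt; without added base the product stays N-protonated, which prevents premature loss of amine and formation of the methylene-bis dimer.

Step 16
Reactants: 26 tris(butanoylphloroglucinol) with free C3 on ring B; 29 ring A Mannich salt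
Product: 31 2-butanoyl-6-[(3-butanoyl-5-{[3-butanoyl-5-({3-butanoyl-2,4,6-trihydroxy-5-methylphenyl}methyl)-2,4,6-trihydroxyphenyl]methyl}-2,4,6-trihydroxyphenyl)methyl]-3,5-dihydroxy-4,4-dimethylcyclohexa-2,5-dien-1-one (CNP0246352.0), via ring A methide 30 (not isolated)
Conditions: NaOAc, MeCN, rt to 40 °C; then 1 M HCl
Reagents that add atoms: none
Why: Acetate triggers E1cB loss of dimethylamine from the Mannich salt to give methide 30, a doubly activated Michael acceptor, which the only free nucleophilic carbon of 26 (C3 of ring B) captures by Michael addition and rearomatisation (quinone-methide-type alkylation of an acylphloroglucinol); neither partner can couple with itself through carbon, and the buffered medium avoids base-induced bridge exchange.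

**Compound list**

1 | 2,4,6-trihydroxybenzaldehyde | O=Cc1c(O)cc(O)cc1O | starting material
2 | 2,4,6-tris(benzyloxy)benzaldehyde | O=Cc1c(OCc2ccccc2)cc(OCc2ccccc2)cc1OCc1ccccc1 | intermediate
3 | 2,4,6-trihydroxytoluene | Cc1c(O)cc(O)cc1O | starting material
4 | N-[(2,4,6-trihydroxy-3-methylphenyl)methylidene]-N-methylmethanaminium chloride | C[N+](C)=Cc1c(O)c(C)c(O)cc1O.[Cl-] | intermediate (not isolated)
5 | 2,4,6-trihydroxy-3-methylbenzaldehyde | O=Cc1c(O)c(C)c(O)cc1O | intermediate
6 | 2,4,6-tris(benzyloxy)-3-methylbenzaldehyde | O=Cc1c(OCc2ccccc2)c(C)c(OCc2ccccc2)cc1OCc1ccccc1 | intermediate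
7 | methyl acetoacetate | COC(=O)CC(C)=O | starting material
8 | methyl acetoacetate dianion (sodium lithium salt) | COC(=O)[CH-]C(=O)[CH2-].[Na+].[Li+] | intermediate (not isolated)
9 | methyl 5-hydroxy-3-oxo-5-[2,4,6-tris(benzyloxy)phenyl]pentanoate (racemic) | COC(=O)CC(=O)CC(O)c1c(OCc2ccccc2)cc(OCc2ccccc2)cc1OCc1ccccc1 | intermediate (not isolated)
10 | methyl (4E)-3-oxo-5-[2,4,6-tris(benzyloxy)phenyl]pent-4-enoate | COC(=O)CC(=O)/C=C/c1c(OCc2ccccc2)cc(OCc2ccccc2)cc1OCc1ccccc1 | intermediate
11 | methyl (4E)-2-{[2,4,6-tris(benzyloxy)-3-methylphenyl]methylidene}-3-oxo-5-[2,4,6-tris(benzyloxy)phenyl]pent-4-enoate (E/Z mixture at C2 alkylidene) | COC(=O)C(=Cc1c(OCc2ccccc2)c(C)c(OCc2ccccc2)cc1OCc1ccccc1)C(=O)/C=C/c1c(OCc2ccccc2)cc(OCc2ccccc2)cc1OCc1ccccc1 | intermediate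
12 | methyl 2-{[2,4,6-tris(benzyloxy)-3-methylphenyl]methyl}-3-oxo-5-[2,4,6-tris(benzyloxy)phenyl]pentanoate (racemic) | COC(=O)C(Cc1c(OCc2ccccc2)c(C)c(OCc2ccccc2)cc1OCc1ccccc1)C(=O)CCc1c(OCc2ccccc2)cc(OCc2ccccc2)cc1OCc1ccccc1 | intermediate
13 | methyl 2-{[2,4,6-tris(benzyloxy)-3-methylphenyl]methyl}-5-[2,4,6-tris(benzyloxy)phenyl]-3-(trimethylsilyloxy)pent-2-enoate (E/Z mixture) | COC(=O)C(Cc1c(OCc2ccccc2)c(C)c(OCc2ccccc2)cc1OCc1ccccc1)=C(O[Si](C)(C)C)CCc1c(OCc2ccccc2)cc(OCc2ccccc2)cc1OCc1ccccc1 | intermediate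
14 | lithium dienolate of 13 (O-lithium ketene acetal) | COC(O[Li])=C(Cc1c(OCc2ccccc2)c(C)c(OCc2ccccc2)cc1OCc1ccccc1)C(O[Si](C)(C)C)=CCc1c(OCc2ccccc2)cc(OCc2ccccc2)cc1OCc1ccccc1 | intermediate (not isolated)
15 | 1-methoxy-2-{[2,4,6-tris(benzyloxy)-3-methylphenyl]methyl}-4-{[2,4,6-tris(benzyloxy)phenyl]methyl}-1,3-bis(trimethylsilyloxy)buta-1,3-diene (mixture of double-bond isomers) | COC(O[Si](C)(C)C)=C(Cc1c(OCc2ccccc2)c(C)c(OCc2ccccc2)cc1OCc1ccccc1)C(O[Si](C)(C)C)=CCc1c(OCc2ccccc2)cc(OCc2ccccc2)cc1OCc1ccccc1 | intermediate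
16 | ethoxyacetylene | CCOC#C | starting material
17 | N-methoxy-N-methylbutanamide | CCCC(=O)N(C)OC | starting material
18 | lithium ethoxyacetylide | CCOC#C[Li] | intermediate (not isolated)
19 | lithium 1-ethoxy-3-[methoxy(methyl)amino]hex-1-yn-3-olate (racemic) | CCCC(O[Li])(N(C)OC)C#COCC | intermediate (not isolated)
20 | 1-ethoxyhex-1-yn-3-one | CCCC(=O)C#COCC | intermediate
21 | 1-[2-ethoxy-6-methoxy-3-{[2,4,6-tris(benzyloxy)phenyl]methyl}-5-{[2,4,6-tris(benzyloxy)-3-methylphenyl]methyl}-4,6-bis(trimethylsilyloxy)cyclohexa-1,4-dien-1-yl]butan-1-one (racemic diastereomer mixture) | CCCC(=O)C1=C(OCC)C(Cc2c(OCc3ccccc3)cc(OCc3ccccc3)cc2OCc2ccccc2)C(O[Si](C)(C)C)=C(Cc2c(OCc3ccccc3)c(C)c(OCc3ccccc3)cc2OCc2ccccc2)C1(OC)O[Si](C)(C)C | intermediate (not isolated)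
22 | 1-[6-ethoxy-2-hydroxy-3-{[2,4,6-tris(benzyloxy)-3-methylphenyl]methyl}-5-{[2,4,6-tris(benzyloxy)phenyl]methyl}-4-(trimethylsilyloxy)phenyl]butan-1-one | CCCC(=O)c1c(O)c(Cc2c(OCc3ccccc3)c(C)c(OCc3ccccc3)cc2OCc2ccccc2)c(O[Si](C)(C)C)c(Cc2c(OCc3ccccc3)cc(OCc3ccccc3)cc2OCc2ccccc2)c1OCC | intermediate (not isolated)
23 | 1-[6-ethoxy-2,4-dihydroxy-3-{[2,4,6-tris(benzyloxy)-3-methylphenyl]methyl}-5-{[2,4,6-tris(benzyloxy)phenyl]methyl}phenyl]butan-1-one | CCCC(=O)c1c(O)c(Cc2c(OCc3ccccc3)c(C)c(OCc3ccccc3)cc2OCc2ccccc2)c(O)c(Cc2c(OCc3ccccc3)cc(OCc3ccccc3)cc2OCc2ccccc2)c1OCC | intermediate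
24 | 1-[2,4,6-tris(benzyloxy)-3-({3-butanoyl-5-[(3-butanoyl-2,4,6-tris(benzyloxy)phenyl)methyl]-4-ethoxy-2,6-dihydroxyphenyl}methyl)-5-methylphenyl]butan-1-one | CCCC(=O)c1c(O)c(Cc2c(OCc3ccccc3)c(C)c(OCc3ccccc3)c(C(=O)CCC)c2OCc2ccccc2)c(O)c(Cc2c(OCc3ccccc3)cc(OCc3ccccc3)c(C(=O)CCC)c2OCc2ccccc2)c1OCC | intermediate
25 | 1-[3-({3-butanoyl-5-[(3-butanoyl-2,4,6-trihydroxyphenyl)methyl]-4-ethoxy-2,6-dihydroxyphenyl}methyl)-2,4,6-trihydroxy-5-methylphenyl]butan-1-one | CCCC(=O)c1c(O)c(Cc2c(O)c(C)c(O)c(C(=O)CCC)c2O)c(O)c(Cc2c(O)cc(O)c(C(=O)CCC)c2O)c1OCC | intermediate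
26 | 1-[3-({3-butanoyl-5-[(3-butanoyl-2,4,6-trihydroxyphenyl)methyl]-2,4,6-trihydroxyphenyl}methyl)-2,4,6-trihydroxy-5-methylphenyl]butan-1-one | CCCC(=O)c1c(O)c(Cc2c(O)c(C)c(O)c(C(=O)CCC)c2O)c(O)c(Cc2c(O)cc(O)c(C(=O)CCC)c2O)c1O | intermediate
27 | 1-(2,4,6-trihydroxyphenyl)butan-1-one | CCCC(=O)c1c(O)cc(O)cc1O | starting material
28 | 2-butanoyl-3,5-dihydroxy-4,4-dimethylcyclohexa-2,5-dien-1-one | CCCC(=O)C1=C(O)C(C)(C)C(O)=CC1=O | intermediate
29 | 2-butanoyl-6-[(dimethylamino)methyl]-3,5-dihydroxy-4,4-dimethylcyclohexa-2,5-dien-1-one hydroiodide | CCCC(=O)C1=C(O)C(C)(C)C(O)=C(C[NH+](C)C)C1=O.[I-] | intermediate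
30 | 2-butanoyl-3-hydroxy-4,4-dimethyl-6-methylidenecyclohex-2-ene-1,5-dione | CCCC(=O)C1=C(O)C(C)(C)C(=O)C(=C)C1=O | intermediate (not isolated)
31 | 2-butanoyl-6-[(3-butanoyl-5-{[3-butanoyl-5-({3-butanoyl-2,4,6-trihydroxy-5-methylphenyl}methyl)-2,4,6-trihydroxyphenyl]methyl}-2,4,6-trihydroxyphenyl)methyl]-3,5-dihydroxy-4,4-dimethylcyclohexa-2,5-dien-1-one (CNP0246352.0) | CCCC(=O)C1=C(O)C(C)(C)C(O)=C(Cc2c(O)c(Cc3c(O)c(Cc4c(O)c(C)c(O)c(C(=O)CCC)c4O)c(O)c(C(=O)CCC)c3O)c(O)c(C(=O)CCC)c2O)C1=O | target

**Totals**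

Total step count: 16.
Longest linear sequence: 11 steps (steps 2, 3, 5, 6, 7, 8, 10, 11, 12, 13, 16 from compound 3; the sequence from compound 1 through steps 1 and 4 is equally long).

**Steps most likely to fail**

Step 10. The crowded 2,4-disubstituted diene may not engage the donor-deactivated ynone before the ynol ether decomposes thermally (retro-ene loss of ethene). A first-formed zwitterion may also close onto the ketone carbonyl instead of C1, or simply be protonated. The fallback divides the two bond formations into two known ionic operations and sets out from 15 and 20. TiCl4 in CH2Cl2 at –78 °C should bring about Mukaiyama–Michael addition of the diene terminus to the ethoxy-bearing carbon, and aqueous work-up should deliver the open-chain vinylogous ester F1. NaOMe in MeOH should then close ring C by Dieckmann condensation of the vinylogous enolate carbon onto the methyl ester, and enolisation of the resulting cyclohexadienone brings the route back at 23.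

Step 11. Ring B may be acylated twice, the crowded C5 of ring D may react incompletely, or the acid released may cause benzyl migration on the electron-rich rings. The fallback moves the acylation to the free phenol stage, where C-acylation is self-limiting, and sets out from 23. Hydrogenolysis (H2, Pd/C, EtOAc–MeOH) should give the hexaphenol ethyl ether F2. A Houben–Hoesch reaction (butanenitrile, ZnCl2, HCl, Et2O, 0 °C) should then place one ketimine on ring D and one on ring B, giving the bis(ketimine) F3, whose hydrolysis in warm water rejoins the route at 25.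

Step 16. Methide 30 may be recaptured by the released amine faster than ring B attacks it, or the basic medium may induce exchange of methylene bridges and scramble the oligomer. The fallback reverses the roles of the partners and sets out from 26. Aqueous CH2O and Me2NH in EtOH should give the ring B Mannich base F4. Warming F4 with 28 in dioxane should expel dimethylamine to form the ring B ortho-quinone methide F5, which C6 of 28, the most nucleophilic carbon present, should capture to arrive at 31.

**Further compounds**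

F1 | step 10 | methyl 5-ethoxy-3,7-dioxo-2-{[2,4,6-tris(benzyloxy)-3-methylphenyl]methyl}-4-{[2,4,6-tris(benzyloxy)phenyl]methyl}dec-5-enoate | COC(=O)C(Cc1c(OCc2ccccc2)c(C)c(OCc2ccccc2)cc1OCc1ccccc1)C(=O)C(Cc1c(OCc2ccccc2)cc(OCc2ccccc2)cc1OCc1ccccc1)C(OCC)=CC(=O)CCC
F2 | step 11 | 1-{6-ethoxy-2,4-dihydroxy-3-[(2,4,6-trihydroxy-3-methylphenyl)methyl]-5-[(2,4,6-trihydroxyphenyl)methyl]phenyl}butan-1-one | CCCC(=O)c1c(O)c(Cc2c(O)c(C)c(O)cc2O)c(O)c(Cc2c(O)cc(O)cc2O)c1OCC
F3 | step 11 | bis(ketimine) of 25, with 1-iminobutyl in place of butanoyl on rings B and D | CCCC(=O)c1c(O)c(Cc2c(O)c(C)c(O)c(C(=N)CCC)c2O)c(O)c(Cc2c(O)cc(O)c(C(=N)CCC)c2O)c1OCC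
F4 | step 16 | Mannich base of 26, with (dimethylamino)methyl on C3 of ring B | CCCC(=O)c1c(O)c(Cc2c(O)c(C)c(O)c(C(=O)CCC)c2O)c(O)c(Cc2c(O)c(CN(C)C)c(O)c(C(=O)CCC)c2O)c1O
F5 | step 16 | ring B ortho-quinone methide of 26 (3-methylidene-4-oxo form of ring B) | C=C1C(=O)C(C(=O)CCC)=C(O)C(Cc2c(O)c(Cc3c(O)c(C)c(O)c(C(=O)CCC)c3O)c(O)c(C(=O)CCC)c2O)=C1O
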